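**Plan**

- Locants: arene C1 carries the CH2CH2 bridge, C3 the cyclopentyl ring, C4 and C5 the oxygens; ring C1' is the quaternary stereocentre, C2' the CMe2 carbon, C3'–C5' the methylenes.
- Retrosynthesis: the phenols are masked as methyl ethers, C4' becomes a ketone, and each C1' methyl is tied back to C5' (which also gains a phenylsulfonyl group), giving two 1-sulfonylbicyclo[3.1.0]hexan-2-ones.
- Enabling feature: the C1' methyl and ring carbon C5' sit on the same aryl-bearing carbon, so C1' and its methyl carbon can be the two carbons of a 2-aryl-1-alkene and C5' a carbene that bridges them. Cutting C5'–C1' and C5'–CH2 together at both ends leads to a bis(α-diazo-β-keto sulfone).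
- Further back: C2'–C3' by Johnson–Claisen rearrangement, aryl C3–C1' by Suzuki coupling, and the central CH2–CH2 bond by reductive coupling of 3-bromo-4,5-dimethoxybenzaldehyde.
- Forward: bibenzyl core first, both side chains grown in parallel, then two cyclopentanone and two cyclopropane rings closed at once; the cyclopropanes are opened to release the methyls, followed by desulfonylation, deoxygenation and demethylation.
- Stereochemistry: both (S)-C1' centres are set in the double cyclopropanation by a chiral copper(I)–bisoxazoline catalyst; they are all-carbon quaternary and are not touched afterwards.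

Key step: step 9

Assumption: the (S,S)-bisoxazoline is taken to give the (1S,5R) bicycles drawn for 17; the sense of induction is to be confirmed on the first run and the (R,R)-ligand used if it proves opposite.

**Route**

Step 1
Reactants: 1 3-bromo-4,5-dimethoxybenzaldehyde (two molecules)
Product: 2 (E)-1,2-bis(3-bromo-4,5-dimethoxyphenyl)ethene
Conditions: TiCl4, Zn, THF, reflux
Reagents that add atoms: none
Why: McMurry reductive carbonyl coupling with low-valent titanium joins the two aldehyde carbons as the future CH2–CH2 bridge in one operation, and aryl bromides and methyl ethers are inert to it.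

Step 2
Reactants: 2 (E)-1,2-bis(3-bromo-4,5-dimethoxyphenyl)ethene
Product: 3 1,2-bis(3-bromo-4,5-dimethoxyphenyl)ethane
Conditions: H2 (1 atm), PtO2 (cat.), EtOAc, rt
Reagents that add atoms: none
Why: Catalytic hydrogenation of the stilbene double bond over platinum, which unlike palladium has little tendency to hydrogenolyse aryl C–Br bonds at ambient pressure, should saturate the bridge and leave both bromides in place.

Step 3
Reactants: 3 1,2-bis(3-bromo-4,5-dimethoxyphenyl)ethane; 4 bis(pinacolato)diboron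
Product: 5 1,2-bis[3,4-dimethoxy-5-(4,4,5,5-tetramethyl-1,3,2-dioxaborolan-2-yl)phenyl]ethane
Conditions: Pd(dppf)Cl2 (cat.), KOAc, 1,4-dioxane, 90 °C
Reagents that add atoms: bis(pinacolato)diboron 4, CC1(C)OB(OC1(C)C)B1OC(C)(C)C(C)(C)O1
Why: Miyaura borylation converts both electron-rich aryl bromides into pinacol boronates under weakly basic conditions that the methoxy groups tolerate.

Step 4
Reactants: 5 1,2-bis[3,4-dimethoxy-5-(4,4,5,5-tetramethyl-1,3,2-dioxaborolan-2-yl)phenyl]ethane; 6 ethyl 2-bromo-3-methylbut-2-enoate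
Product: 7 diethyl 2,2'-[ethane-1,2-diylbis(2,3-dimethoxy-5,1-phenylene)]bis(3-methylbut-2-enoate)
Conditions: Pd(OAc)2/SPhos (cat.), K3PO4, toluene–H2O, 90 °C
Reagents that add atoms: ethyl 2-bromo-3-methylbut-2-enoate 6, CCOC(=O)C(Br)=C(C)C
Why: Suzuki–Miyaura coupling forms the aryl C3–C1' bond, the α-bromo enoate being activated for oxidative addition, the bulky biaryl phosphine carrying the hindered reductive elimination and the phosphate base sparing the esters.

Step 5
Reactants: 7 diethyl 2,2'-[ethane-1,2-diylbis(2,3-dimethoxy-5,1-phenylene)]bis(3-methylbut-2-enoate)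
Product: 8 2,2'-[ethane-1,2-diylbis(2,3-dimethoxy-5,1-phenylene)]bis(3-methylbut-2-en-1-ol)
Conditions: DIBAL-H, CH2Cl2, −78 → 0 °C; Rochelle salt
Reagents that add atoms: none
Why: DIBAL-H reduces conjugated esters in 1,2-fashion to primary allylic alcohols without touching the tetrasubstituted alkenes.

Step 6
Reactants: 8 2,2'-[ethane-1,2-diylbis(2,3-dimethoxy-5,1-phenylene)]bis(3-methylbut-2-en-1-ol); 9 triethyl orthoacetate
Product: 12 diethyl 4,4'-[ethane-1,2-diylbis(2,3-dimethoxy-5,1-phenylene)]bis(3,3-dimethylpent-4-enoate), via bis(mixed orthoester) 10 (not isolated), via bis(ketene acetal) 11 (not isolated)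
Conditions: EtCO2H (cat.), neat 9, sealed tube, 175 °C
Reagents that add atoms: triethyl orthoacetate 9, CCOC(C)(OCC)OCC
Why: Johnson–Claisen rearrangement, a [3,3] sigmatropic shift of the ketene acetal formed in situ, makes the C2'–C3' bond at the dimethyl-substituted alkene terminus (giving quaternary C2') and moves the double bond into the required Ar–C(=CH2) position, as is established for 2-aryl-3-methylbut-2-en-1-ols.

Step 7
Reactants: 12 diethyl 4,4'-[ethane-1,2-diylbis(2,3-dimethoxy-5,1-phenylene)]bis(3,3-dimethylpent-4-enoate); 13 methyl phenyl sulfone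
Product: 14 1,2-bis{3-[3,3-dimethyl-5-oxo-6-(phenylsulfonyl)hex-1-en-2-yl]-4,5-dimethoxyphenyl}ethane
Conditions: n-BuLi, THF, −78 → 0 °C; then 12, 0 °C → rt; aq. NH4Cl
Reagents that add atoms: methyl phenyl sulfone 13, CS(=O)(=O)c1ccccc1
Why: Claisen-type acylation of α-lithiated methyl phenyl sulfone by the esters gives the β-keto sulfones, a second equivalent of the carbanion converting each product into its enolate and so preventing over-addition.

Step 8
Reactants: 14 1,2-bis{3-[3,3-dimethyl-5-oxo-6-(phenylsulfonyl)hex-1-en-2-yl]-4,5-dimethoxyphenyl}ethane; 15 4-acetamidobenzenesulfonyl azide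
Product: 16 1,2-bis{3-[6-diazo-3,3-dimethyl-5-oxo-6-(phenylsulfonyl)hex-1-en-2-yl]-4,5-dimethoxyphenyl}ethane
Conditions: Et3N, MeCN, 0 °C → rt
Reagents that add atoms: 4-acetamidobenzenesulfonyl azide 15, CC(=O)Nc1ccc(cc1)S(=O)(=O)N=[N+]=[N-]
Why: Regitz diazo transfer from a sulfonyl azide to the doubly activated methylene between ketone and sulfone proceeds under mild amine base and leaves the alkenes untouched.

Step 9
Reactants: 16 1,2-bis{3-[6-diazo-3,3-dimethyl-5-oxo-6-(phenylsulfonyl)hex-1-en-2-yl]-4,5-dimethoxyphenyl}ethane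
Product: 17 1,2-bis{3-[(1S,5R)-2,2-dimethyl-4-oxo-5-(phenylsulfonyl)bicyclo[3.1.0]hexan-1-yl]-4,5-dimethoxyphenyl}ethane (cis-fused; bicycle numbered from the aryl-bearing carbon)
Conditions: CuOTf·½C6H6 (20 mol %), (S,S)-iPr-box [2,2'-(propane-2,2-diyl)bis((4S)-4-isopropyl-4,5-dihydrooxazole), 30 mol %], toluene, 50 °C, slow addition of 16
Reagents that add atoms: none
Why: Copper(I)–bisoxazoline decomposes each diazo group with loss of N2 to an electrophilic copper carbene at C5', which adds to the tethered electron-rich 2-aryl alkene in a concerted, asynchronous (2+1) cycloaddition in which the bond to the CH2 terminus leads and the bond to C1' follows. The closest known reaction type is the copper(I)–bisoxazoline-catalysed enantioselective intramolecular cyclopropanation of α-diazo-β-keto sulfones to 1-sulfonylbicyclo[3.1.0]hexan-2-ones. Each cyclopentanone ring closes through the C5'–C1' bond across the three-atom tether C4'(=O)–C3'–C2' (five-membered, exo with respect to the alkene), and each cyclopropane closes in the same event through the C5'–CH2 bond. C1' is set by the choice of alkene face, which the C2-symmetric ligand on the copper carbene controls, and C5' follows from C1' because suprafacial addition across a three-atom tether can only give the cis-fused bicycle. The step needs enantioface selectivity at both alkenes and chemoselectivity for cyclopropanation over C–H insertion into the gem-methyl groups; the first rests on the catalyst acting on a carbene that its sulfonyl group and CMe2 neighbour restrict to one folded conformer, the second on the preference of copper carbenes for an electron-rich 1,1-disubstituted alkene held close by the gem-dimethyl effect. Since the two ends react independently, a wrong-face event at one end should appear as a separable meso diastereomer, which should raise the enantiomeric purity of the C2-symmetric product above that of a single cyclopropanation.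

Step 10
Reactants: 17 1,2-bis{3-[(1S,5R)-2,2-dimethyl-4-oxo-5-(phenylsulfonyl)bicyclo[3.1.0]hexan-1-yl]-4,5-dimethoxyphenyl}ethane
Product: 18 1,2-bis{3-[(1S)-1,2,2-trimethyl-4-oxo-5-(phenylsulfonyl)cyclopentyl]-4,5-dimethoxyphenyl}ethane (epimer mixture at the sulfonyl-bearing carbon)
Conditions: SmI2, HMPA, t-BuOH, THF, −78 → 0 °C
Reagents that add atoms: none
Why: Electron-transfer reductive opening of a cyclopropyl ketone activated by the geminal sulfone cleaves the bond that overlaps with the carbonyl π system, here the external C5'–CH2 bond (the internal C5'–C1' bond lies in the nodal plane), so the CH2 radical is reduced and protonated to the C1' methyl while the sulfone-stabilised samarium enolate protects the ketone; C1' is not involved and keeps its configuration, and the sulfonyl-bearing carbon is formed without control because it is removed next.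

Step 11
Reactants: 18 1,2-bis{3-[(1S)-1,2,2-trimethyl-4-oxo-5-(phenylsulfonyl)cyclopentyl]-4,5-dimethoxyphenyl}ethane
Product: 19 1,2-bis{3-[(1S)-1,2,2-trimethyl-4-oxocyclopentyl]-4,5-dimethoxyphenyl}ethane
Conditions: Al(Hg), THF–H2O, rt
Reagents that add atoms: none
Why: Aluminium-amalgam reductive desulfonylation of a β-keto sulfone cleaves the C–S bond next to the carbonyl under near-neutral conditions that leave ketone and aryl ethers intact, and it removes the only uncontrolled stereocentre.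

Step 12
Reactants: 19 1,2-bis{3-[(1S)-1,2,2-trimethyl-4-oxocyclopentyl]-4,5-dimethoxyphenyl}ethane
Product: 21 1,2-bis{3,4-dimethoxy-5-[(1S)-1,2,2-trimethylcyclopentyl]phenyl}ethane, via bis(hydrazone) 20 (not isolated)
Conditions: N2H4·H2O, KOH, diethylene glycol, 130 → 195 °C
Reagents that add atoms: none
Why: Wolff–Kishner reduction (Huang-Minlon procedure) removes the unhindered ring carbonyl through its hydrazone, the quaternary C1' centre cannot epimerise in base, and any aryl ether cleaved by hot hydroxide converges on the same product in the last step.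

Step 13
Reactants: 21 1,2-bis{3,4-dimethoxy-5-[(1S)-1,2,2-trimethylcyclopentyl]phenyl}ethane
Product: 23 5,5'-(ethane-1,2-diyl)bis{3-[(1S)-1,2,2-trimethylcyclopentyl]benzene-1,2-diol} (CNP0144189.1), via bis(bromobenzodioxaborole) 22 (not isolated)
Conditions: BBr3, CH2Cl2, −78 → 0 °C; then degassed H2O
Reagents that add atoms: none
Why: Boron tribromide cleaves the four aryl methyl ethers through aryloxyboron intermediates that are hydrolysed on aqueous work-up, conditions that do not affect the all-carbon quaternary centres.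

**Compound list**

1 | 3-bromo-4,5-dimethoxybenzaldehyde | COc1cc(C=O)cc(Br)c1OC | starting material
2 | (E)-1,2-bis(3-bromo-4,5-dimethoxyphenyl)ethene | COc1cc(/C=C/c2cc(OC)c(OC)c(Br)c2)cc(Br)c1OC | intermediate
3 | 1,2-bis(3-bromo-4,5-dimethoxyphenyl)ethane | COc1cc(CCc2cc(OC)c(OC)c(Br)c2)cc(Br)c1OC | intermediate
4 | bis(pinacolato)diboron | CC1(C)OB(OC1(C)C)B1OC(C)(C)C(C)(C)O1 | starting material
5 | 1,2-bis[3,4-dimethoxy-5-(4,4,5,5-tetramethyl-1,3,2-dioxaborolan-2-yl)phenyl]ethane | COc1cc(CCc2cc(OC)c(OC)c(B3OC(C)(C)C(C)(C)O3)c2)cc(B2OC(C)(C)C(C)(C)O2)c1OC | intermediate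
6 | ethyl 2-bromo-3-methylbut-2-enoate | CCOC(=O)C(Br)=C(C)C | starting material
7 | diethyl 2,2'-[ethane-1,2-diylbis(2,3-dimethoxy-5,1-phenylene)]bis(3-methylbut-2-enoate) | COc1cc(CCc2cc(OC)c(OC)c(C(C(=O)OCC)=C(C)C)c2)cc(C(C(=O)OCC)=C(C)C)c1OC | intermediate
8 | 2,2'-[ethane-1,2-diylbis(2,3-dimethoxy-5,1-phenylene)]bis(3-methylbut-2-en-1-ol) | COc1cc(CCc2cc(OC)c(OC)c(C(CO)=C(C)C)c2)cc(C(CO)=C(C)C)c1OC | intermediate
9 | triethyl orthoacetate | CCOC(C)(OCC)OCC | starting material
10 | 1,2-bis{3-[1-[(1,1-diethoxyethoxy)methyl]-2-methylprop-1-en-1-yl]-4,5-dimethoxyphenyl}ethane (bis mixed orthoester, not isolated) | COc1cc(CCc2cc(OC)c(OC)c(C(COC(C)(OCC)OCC)=C(C)C)c2)cc(C(COC(C)(OCC)OCC)=C(C)C)c1OC | intermediate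
11 | 1,2-bis{3-[1-{[(1-ethoxyethenyl)oxy]methyl}-2-methylprop-1-en-1-yl]-4,5-dimethoxyphenyl}ethane (bis ketene acetal, not isolated) | COc1cc(CCc2cc(OC)c(OC)c(C(COC(=C)OCC)=C(C)C)c2)cc(C(COC(=C)OCC)=C(C)C)c1OC | intermediate
12 | diethyl 4,4'-[ethane-1,2-diylbis(2,3-dimethoxy-5,1-phenylene)]bis(3,3-dimethylpent-4-enoate) | COc1cc(CCc2cc(OC)c(OC)c(C(=C)C(C)(C)CC(=O)OCC)c2)cc(C(=C)C(C)(C)CC(=O)OCC)c1OC | intermediate
13 | methyl phenyl sulfone | CS(=O)(=O)c1ccccc1 | starting material
14 | 1,2-bis{3-[3,3-dimethyl-5-oxo-6-(phenylsulfonyl)hex-1-en-2-yl]-4,5-dimethoxyphenyl}ethane | COc1cc(CCc2cc(OC)c(OC)c(C(=C)C(C)(C)CC(=O)CS(=O)(=O)c3ccccc3)c2)cc(C(=C)C(C)(C)CC(=O)CS(=O)(=O)c2ccccc2)c1OC | intermediate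
15 | 4-acetamidobenzenesulfonyl azide | CC(=O)Nc1ccc(cc1)S(=O)(=O)N=[N+]=[N-] | starting material
16 | 1,2-bis{3-[6-diazo-3,3-dimethyl-5-oxo-6-(phenylsulfonyl)hex-1-en-2-yl]-4,5-dimethoxyphenyl}ethane | COc1cc(CCc2cc(OC)c(OC)c(C(=C)C(C)(C)CC(=O)C(=[N+]=[N-])S(=O)(=O)c3ccccc3)c2)cc(C(=C)C(C)(C)CC(=O)C(=[N+]=[N-])S(=O)(=O)c2ccccc2)c1OC | intermediate
17 | 1,2-bis{3-[(1S,5R)-2,2-dimethyl-4-oxo-5-(phenylsulfonyl)bicyclo[3.1.0]hexan-1-yl]-4,5-dimethoxyphenyl}ethane | COc1cc(CCc2cc(OC)c(OC)c([C@@]34C[C@]3(S(=O)(=O)c3ccccc3)C(=O)CC4(C)C)c2)cc([C@@]23C[C@]2(S(=O)(=O)c2ccccc2)C(=O)CC3(C)C)c1OC | intermediate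
18 | 1,2-bis{3-[(1S)-1,2,2-trimethyl-4-oxo-5-(phenylsulfonyl)cyclopentyl]-4,5-dimethoxyphenyl}ethane (epimers at the sulfonyl-bearing carbon) | COc1cc(CCc2cc(OC)c(OC)c([C@@]3(C)C(S(=O)(=O)c4ccccc4)C(=O)CC3(C)C)c2)cc([C@@]2(C)C(S(=O)(=O)c3ccccc3)C(=O)CC2(C)C)c1OC | intermediate
19 | 1,2-bis{3-[(1S)-1,2,2-trimethyl-4-oxocyclopentyl]-4,5-dimethoxyphenyl}ethane | CC1(C)CC(=O)C[C@]1(C)c1cc(CCc2cc(OC)c(OC)c([C@@]3(C)CC(=O)CC3(C)C)c2)cc(OC)c1OC | intermediate
20 | 1,2-bis{3-[(1S)-4-hydrazinylidene-1,2,2-trimethylcyclopentyl]-4,5-dimethoxyphenyl}ethane (not isolated) | CC1(C)CC(=NN)C[C@]1(C)c1cc(CCc2cc(OC)c(OC)c([C@@]3(C)CC(=NN)CC3(C)C)c2)cc(OC)c1OC | intermediate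
21 | 1,2-bis{3,4-dimethoxy-5-[(1S)-1,2,2-trimethylcyclopentyl]phenyl}ethane | CC1(C)CCC[C@]1(C)c1cc(CCc2cc(OC)c(OC)c([C@@]3(C)CCCC3(C)C)c2)cc(OC)c1OC | intermediate
22 | 1,2-bis{2-bromo-7-[(1S)-1,2,2-trimethylcyclopentyl]-1,3,2-benzodioxaborol-5-yl}ethane (not isolated) | CC1(C)CCC[C@]1(C)c1cc(CCc2cc3OB(Br)Oc3c([C@@]3(C)CCCC3(C)C)c2)cc2OB(Br)Oc12 | intermediate
23 | 5,5'-(ethane-1,2-diyl)bis{3-[(1S)-1,2,2-trimethylcyclopentyl]benzene-1,2-diol} | CC1(C)CCC[C@]1(C)c1cc(CCc2cc(O)c(O)c([C@@]3(C)CCCC3(C)C)c2)cc(O)c1O | target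

**Count and risks**

Total step count: 13. Longest linear sequence: 13 steps (1 → 23); compounds 4, 6, 9, 13 and 15 are purchased.

Step 9. The enantioface discrimination at the hindered, ortho-methoxy-substituted aryl alkene may be incomplete, so that much material ends up as the meso diastereomer, or the carbene may be diverted into C–H insertion at a gem-methyl group. The fallback changes the carbene substituent to a bulkier arylsulfonyl group and sets out from 12. Acylation of lithiated methyl mesityl sulfone (n-BuLi, THF) by 12 should give 1,2-bis{3-[6-(mesitylsulfonyl)-3,3-dimethyl-5-oxohex-1-en-2-yl]-4,5-dimethoxyphenyl}ethane F1. Diazo transfer with 15 and Et3N should give 1,2-bis{3-[6-diazo-6-(mesitylsulfonyl)-3,3-dimethyl-5-oxohex-1-en-2-yl]-4,5-dimethoxyphenyl}ethane F2. The same copper(I)–bisoxazoline cyclopropanation should give 1,2-bis{3-[(1S,5R)-5-(mesitylsulfonyl)-2,2-dimethyl-4-oxobicyclo[3.1.0]hexan-1-yl]-4,5-dimethoxyphenyl}ethane F3. Samarium diiodide opening as in step 10 should give 1,2-bis{3-[(1S)-5-(mesitylsulfonyl)-1,2,2-trimethyl-4-oxocyclopentyl]-4,5-dimethoxyphenyl}ethane F4, and aluminium amalgam as in step 11 brings the material back to the route at 19.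

Step 10. Electron transfer may expel sulfinate before the ring opens, leaving a cyclopropyl ketone that samarium diiodide opens far less readily. It may also break the internal bond toward the aryl-stabilised position, or samarium(III) may ionise the donor–acceptor cyclopropane. The fallback replaces electron transfer by a two-electron nucleophilic opening and sets out from 17. Sodium benzeneselenolate (PhSeH, NaH, DMF, 0 °C → rt) should attack the cyclopropane CH2, the only ring carbon open to SN2 displacement, in a homoconjugate addition that releases the keto sulfone enolate. This should give 1,2-bis{3-[(1R)-2,2-dimethyl-4-oxo-1-[(phenylselanyl)methyl]-5-(phenylsulfonyl)cyclopentyl]-4,5-dimethoxyphenyl}ethane F5. Radical deselenation with Bu3SnH and AIBN (benzene, 80 °C, high hydride concentration to outrun a 1,2-aryl shift of the primary radical) turns CH2SePh into the C1' methyl and returns to the route at 18.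

Step 6. At 175 °C under acid the allylic alcohol may ionise and eliminate to a diene, or the two-fold rearrangement may stop at the half-rearranged stage. The fallback uses an enolate Claisen variant that runs below 70 °C and sets out from 8. Acetylation (Ac2O, pyridine, DMAP) should give ethane-1,2-diylbis(2,3-dimethoxy-5,1-phenylene)bis(3-methylbut-2-ene-2,1-diyl) diacetate F6. LDA and TMSCl in THF at −78 °C should give the bis(silyl ketene acetal) F7. This should undergo Ireland–Claisen rearrangement on warming to reflux to the bis(trimethylsilyl) 4,4'-[ethane-1,2-diylbis(2,3-dimethoxy-5,1-phenylene)]bis(3,3-dimethylpent-4-enoate) F8. Dilute acid work-up should give 4,4'-[ethane-1,2-diylbis(2,3-dimethoxy-5,1-phenylene)]bis(3,3-dimethylpent-4-enoic acid) F9, and O-alkylation with EtI and K2CO3 in DMF returns to the route at 12.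

**Further compounds**

F1 | step 9 | 1,2-bis{3-[6-(mesitylsulfonyl)-3,3-dimethyl-5-oxohex-1-en-2-yl]-4,5-dimethoxyphenyl}ethane | COc1cc(CCc2cc(OC)c(OC)c(C(=C)C(C)(C)CC(=O)CS(=O)(=O)c3c(C)cc(C)cc3C)c2)cc(C(=C)C(C)(C)CC(=O)CS(=O)(=O)c2c(C)cc(C)cc2C)c1OC
F2 | step 9 | 1,2-bis{3-[6-diazo-6-(mesitylsulfonyl)-3,3-dimethyl-5-oxohex-1-en-2-yl]-4,5-dimethoxyphenyl}ethane | COc1cc(CCc2cc(OC)c(OC)c(C(=C)C(C)(C)CC(=O)C(=[N+]=[N-])S(=O)(=O)c3c(C)cc(C)cc3C)c2)cc(C(=C)C(C)(C)CC(=O)C(=[N+]=[N-])S(=O)(=O)c2c(C)cc(C)cc2C)c1OC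
F3 | step 9 | 1,2-bis{3-[(1S,5R)-5-(mesitylsulfonyl)-2,2-dimethyl-4-oxobicyclo[3.1.0]hexan-1-yl]-4,5-dimethoxyphenyl}ethane | COc1cc(CCc2cc(OC)c(OC)c([C@@]34C[C@]3(S(=O)(=O)c3c(C)cc(C)cc3C)C(=O)CC4(C)C)c2)cc([C@@]23C[C@]2(S(=O)(=O)c2c(C)cc(C)cc2C)C(=O)CC3(C)C)c1OC
F4 | step 9 | 1,2-bis{3-[(1S)-5-(mesitylsulfonyl)-1,2,2-trimethyl-4-oxocyclopentyl]-4,5-dimethoxyphenyl}ethane | COc1cc(CCc2cc(OC)c(OC)c([C@@]3(C)C(S(=O)(=O)c4c(C)cc(C)cc4C)C(=O)CC3(C)C)c2)cc([C@@]2(C)C(S(=O)(=O)c3c(C)cc(C)cc3C)C(=O)CC2(C)C)c1OC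
F5 | step 10 | 1,2-bis{3-[(1R)-2,2-dimethyl-4-oxo-1-[(phenylselanyl)methyl]-5-(phenylsulfonyl)cyclopentyl]-4,5-dimethoxyphenyl}ethane | COc1cc(CCc2cc(OC)c(OC)c([C@@]3(C[Se]c4ccccc4)C(S(=O)(=O)c4ccccc4)C(=O)CC3(C)C)c2)cc([C@@]2(C[Se]c3ccccc3)C(S(=O)(=O)c3ccccc3)C(=O)CC2(C)C)c1OC
F6 | step 6 | ethane-1,2-diylbis(2,3-dimethoxy-5,1-phenylene)bis(3-methylbut-2-ene-2,1-diyl) diacetate | COc1cc(CCc2cc(OC)c(OC)c(C(COC(C)=O)=C(C)C)c2)cc(C(COC(C)=O)=C(C)C)c1OC
F7 | step 6 | 1,2-bis{3-[1-({[1-(trimethylsilyloxy)ethenyl]oxy}methyl)-2-methylprop-1-en-1-yl]-4,5-dimethoxyphenyl}ethane | COc1cc(CCc2cc(OC)c(OC)c(C(COC(=C)O[Si](C)(C)C)=C(C)C)c2)cc(C(COC(=C)O[Si](C)(C)C)=C(C)C)c1OC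
F8 | step 6 | bis(trimethylsilyl) 4,4'-[ethane-1,2-diylbis(2,3-dimethoxy-5,1-phenylene)]bis(3,3-dimethylpent-4-enoate) | COc1cc(CCc2cc(OC)c(OC)c(C(=C)C(C)(C)CC(=O)O[Si](C)(C)C)c2)cc(C(=C)C(C)(C)CC(=O)O[Si](C)(C)C)c1OC
F9 | step 6 | 4,4'-[ethane-1,2-diylbis(2,3-dimethoxy-5,1-phenylene)]bis(3,3-dimethylpent-4-enoic acid) | COc1cc(CCc2cc(OC)c(OC)c(C(=C)C(C)(C)CC(=O)O)c2)cc(C(=C)C(C)(C)CC(=O)O)c1OC
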